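The numbers in the tables stem from a simulated flask for an exercise; scatter was added.

| setting | delta | gamma | flask |
|---|---|---|---|
| G | 10 mM | 10 mM | 10 mM |
| X | 0.095 µM | 0.38 µM | 0.19 µM |
| remark | run made earlier | run made earlier |  |

| run | time / d | Z / % |
|---|---|---|
| delta | 0.208 | 5.6 |
| delta | 0.500 | 11.0 |
| delta | 1.04 | 16.1 |
| delta | 1.67 | 21.6 |
| delta | 2.00 | 24.3 |
| delta | 3.00 | 31.5 |
| delta | 4.00 | 40.0 |
| gamma | 0.208 | 17.2 |
| gamma | 0.500 | 44.3 |
| gamma | 1.04 | 98.4 |
| gamma | 1.67 | 101.0 |
| gamma | 2.00 | 99.4 |
| gamma | 3.00 | 100.1 |
| gamma | 4.00 | 98.9 |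

(readings scatter by 1 percentage point)

- factor on the rate of making Z when 20 % of the G are converted if X is charged twice over
- factor on the rate when 20 % of the G are converted if X is charged at 0.020 µM instead



1. Z in the gamma run levels off at 100.1 % of the G charged, so G and Z keep their sum and each reading is a conversion. I follow the rate, as a share of the charge per day.

2. At the start, the first reading gives 0.269 /d for delta and 0.827 /d for gamma. That is a factor of 3.07 on a factor of 4.00 in [X], so the start rate roughly follows [X].

3. From 1.67 d to 4.00 d, delta runs at 0.0790 /d. My floor share, the late rate of a run over its start rate, reads 0.293 for delta. This is a floor, not a stop, because Z still climbs.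

4. Delta passes 20 % between 1.04 d and 1.67 d, where its readings give 0.0873 /d. Gamma passes it between 0.208 d and 0.500 d, where its readings give 0.928 /d, faster than its start rate, so gamma shows no slowing at that mark.

5. The flask's [X] is the geometric mean of the [X] of delta and gamma, so I take the geometric mean of their rates at the mark, 0.285 /d, for the flask. Against delta's start rate scaled to the flask's charge, that is a kept share of 0.529.

6. Doubling the flask gives gamma's charge, so I reckon dbl at 3.26. Putting the 0.020 µM charge on delta's floor share, I reckon ratio at 0.0584.

7. The forecast gives 2.8 and 0.02, reasoning from “an apparent order of about 1.7 in X”. Its ratio is lower than mine.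

    G + X → Z + X, rate k1*[G]*[X]/(1 + ([G]/Km1) + ([G]/Ksi1)^2) (15.8 mM, 1.70 mM, k = 3.52 × 10⁶ /M/h)
    X ⇌ J (K = 4.30, k = 0.0393 /h)

The flask gives 2.55 and 0.0312, a ratio above the forecast's and below mine. It reaches 20 % at 0.512 d with a rate of 3.45 mM/d, while X passes into J, a form outside the working round. That rate is a share 0.641 of delta's start rate scaled to the flask's charge. Put on this share, my floor share 0.293 gives the charge of 0.020 µM a factor of 0.0482, against the simulated 0.0312.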